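in all of them: left-handed substrate 0.30 M; right-handed substrate 0.30 M; free catalyst 0.20 mM

| run | partner | protic impurity | stray impurity | remark | time |
|---|---|---|---|---|---|
| winter | 0.45 M | 0.010 M | 74 µM | run made earlier |  |
| spring | 0.45 M | 0.022 M | 74 µM | run made earlier |  |
| dusk | 0.45 M | 0.015 M | 110 µM | run made earlier |  |
| flask | 0.450 M | 0.0150 M | 74 µM |  | 40 h |

- winter (time / h: right-handed substrate / %, left-handed substrate / %, left-handed product / %): 6.00: 50.2, 35.6, 14.1; 12.0: 49.3, 29.8, 20.9; 20.0: 49.1, 25.2, 24.3; 25.0: 48.6, 26.1, 25.0; 30.0: 47.3, 22.3, 28.4; 40.0: 49.4, 21.4, 30.8
- spring (time / h: right-handed substrate / %, left-handed substrate / %, left-handed product / %): 2.50: 49.7, 43.9, 5.6; 8.00: 50.0, 35.1, 17.3; 15.0: 50.6, 27.5, 20.8; 20.0: 49.4, 26.0, 22.4; 30.0: 49.3, 23.9, 27.0; 40.0: 49.9, 22.7, 30.4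
- dusk (time / h: right-handed substrate / %, left-handed substrate / %, left-handed product / %): 4.00: 49.8, 42.1, 8.8; 10.0: 49.8, 37.9, 16.3; 20.0: 50.0, 31.4, 20.1; 30.0: 49.8, 27.1, 23.0; 40.0: 47.6, 24.9, 24.6

(each reading ± 1 percentage point)

- free catalyst is single-handed; left-handed substrate and right-handed substrate are mirror images of each other, charged as a racemate, each of them at the stated concentration
- what was read earlier has a scatter of 1 percentage point, one standard deviation
- steps thought possible: partner + free catalyst + left-handed substrate -> free catalyst + left-handed product; partner + free catalyst + right-handed substrate -> free catalyst + right-handed product; partner + protic impurity -> quenched reagent; partner + free catalyst -> spent catalyst A; free catalyst + stray impurity -> spent catalyst B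

1. whether the excess of right-handed substrate over left-handed substrate among what is left of the two reaches 99% by 40 h (no / yes)
2. the highest excess of right-handed substrate over left-handed substrate among what is left of the two up to 40 h

**Working catalyst.** The flask is charged with 0.20 mM of free catalyst against 74 µM of stray impurity, so the stray impurity, smaller in amount, is the limiting reagent of the poisoning. Follow one molecule of free catalyst: this reckoning takes the poisoning as quick and one to one, so the chance of being lost at that fork is 37.0%. What the poisoning leaves is the working catalyst, the charge minus the stray impurity, here 126 µM. Take the depletion as the logarithm of half the total charge over the left-handed substrate reading. At 20.0 h, winter's depletion over dusk's reads 1.47, and the ratio of their working catalysts is 1.40.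

**The bracket.** Winter has this working catalyst and less protic impurity than the flask, so its last reading, an excess of 39.5%, is taken as the estimate from above. Dusk has the flask's protic impurity but less working catalyst, and gives 31.3% from below. Spring tightens that bound: same working catalyst, more protic impurity, 37.5%. The scatter of a left-handed substrate reading reaches the excess about twice over.

**The forecast.** It says 39%, between 36% and 42%, inside the bracket, and no to 99%, on the view that “the catalyst is dying and conversion stalls”.

**The flask.** Its highest excess is 39.9%, 0.40 percentage points above the winter reading and within that reading's scatter; reaching 99%: no.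

    partner + free catalyst + left-handed substrate → free catalyst + left-handed product (k = 20.0 L² mol⁻² min⁻¹)
    partner + free catalyst + right-handed substrate → free catalyst + right-handed product (k = 0.520 L² mol⁻² min⁻¹)
    partner + protic impurity → quenched reagent (k = 0.0510 L mol⁻¹ min⁻¹)
    partner + free catalyst → spent catalyst A (k = 0.00240 L mol⁻¹ min⁻¹)
    free catalyst + stray impurity → spent catalyst B (k = 490 L mol⁻¹ min⁻¹)

**Working catalyst again.** In the flask, spent catalyst B stands at 37.0% of the catalyst charged after 4.00 h and at 37.0% after 40.0 h, the share reckoned above. A neighbour flask charged with 3.4 × 10⁻⁴ M of free catalyst has 266 µM working, twice this flask's. Its depletion at 40.0 h, 1.65 against 0.867, is also twice as large, and its highest excess is 66.6%.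

Readings and results were computed for substances that don't exist.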